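The two phenols travel as benzyl ethers and are freed last by hydrogenolysis; lactone atoms are numbered O1, C2(=O), C3 (benzyl-bearing), C4 (aroyl-bearing), C5 (OCH2).
Key disconnection C4–C5: the lactone, the only ring made in the route, is closed by a photoredox 5-exo radical cyclisation of an iodomethyl ester onto an (E)-styrene, the benzylic carbon being oxidised to the aryl ketone by DMSO in the same flask.
Enabling feature: C5 lies between ring oxygen O1 and C4, and C4 carries an exocyclic aryl ketone carbon; C4 and that carbon can therefore be stored as a styrene C=C held 5-exo to an O1–CH2 radical by the O1–C2(=O)–C3 ester tether.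
The iodomethyl ester comes from an (R)-2-benzyl-4-arylbut-3-enoic acid (chloromethyl chlorosulfate, then NaI), whose stereocentre (the future C3) is set by Evans alkylation of a styrylacetyl oxazolidinone with a benzylic bromide.
The styrylacetic acid comes from a Wittig reaction of O-benzylvanillin with (2-carboxyethyl)triphenylphosphonium bromide.

Key step: step 8

Step 1
Reactants: 1 4-(benzyloxy)-3-methoxybenzaldehyde; 2 (2-carboxyethyl)triphenylphosphonium bromide
Product: 3 (E)-4-[4-(benzyloxy)-3-methoxyphenyl]but-3-enoic acid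
Conditions: NaN(SiMe3)2 (2.2 equiv), THF, −78 °C to rt; then 1 M HCl
Reagents that add atoms: none
Why: Wittig olefination, in which the ylide from 2 (one equivalent of base is consumed by the carboxylic acid) should give mainly the E styrene with an aromatic aldehyde, and conjugation with the aryl ring keeps the double bond β,γ to the carboxyl group.

Step 2
Reactants: 3 (E)-4-[4-(benzyloxy)-3-methoxyphenyl]but-3-enoic acid; 4 (R)-4-benzyloxazolidin-2-one
Product: 6 (R)-4-benzyl-3-{(E)-4-[4-(benzyloxy)-3-methoxyphenyl]but-3-enoyl}oxazolidin-2-one, via mixed pivalic anhydride 5 (not isolated)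
Conditions: t-BuCOCl, Et3N, THF, −20 °C; then LiCl, 4, −20 °C to rt
Reagents that add atoms: pivaloyl chloride, CC(C)(C)C(=O)Cl (its acyl group is found only in intermediate 5)
Why: N-acylation of the Evans auxiliary through the mixed anhydride with LiCl/Et3N activation needs no strong base, so the styrene-conjugated double bond should stay in place.

Step 3
Reactants: 7 [4-(benzyloxy)-3-methoxyphenyl]methanol
Product: 8 1-(benzyloxy)-4-(bromomethyl)-2-methoxybenzene
Conditions: PBr3 (0.4 equiv), CH2Cl2, 0 °C; used at once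
Reagents that add atoms: phosphorus tribromide, BrP(Br)Br
Why: Substitution of a benzylic alcohol by bromide through its bromophosphite ester is routine, and the electron-rich bromide is not stored.

Step 4
Reactants: 6 (R)-4-benzyl-3-{(E)-4-[4-(benzyloxy)-3-methoxyphenyl]but-3-enoyl}oxazolidin-2-one; 8 1-(benzyloxy)-4-(bromomethyl)-2-methoxybenzene
Product: 10 (R)-4-benzyl-3-{(R,E)-2-[4-(benzyloxy)-3-methoxybenzyl]-4-[4-(benzyloxy)-3-methoxyphenyl]but-3-enoyl}oxazolidin-2-one, via sodium dienolate 9 (not isolated)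
Conditions: NaN(SiMe3)2 (1.1 equiv), THF, −78 °C; then 8, −78 to −40 °C
Reagents that add atoms: sodium bis(trimethylsilyl)amide, C[Si](C)(C)[N-][Si](C)(C)C.[Na+] (its sodium is found only in intermediate 9)
Why: Evans asymmetric alkylation, in which the chelated Z sodium enolate reacts at its α-carbon (keeping the styrene conjugation) on the face away from the 4-benzyl group of the auxiliary, which with the (R)-auxiliary should set the (R) centre that becomes C3.

Step 5
Reactants: 10 (R)-4-benzyl-3-{(R,E)-2-[4-(benzyloxy)-3-methoxybenzyl]-4-[4-(benzyloxy)-3-methoxyphenyl]but-3-enoyl}oxazolidin-2-one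
Product: 12 (R,E)-2-[4-(benzyloxy)-3-methoxybenzyl]-4-[4-(benzyloxy)-3-methoxyphenyl]but-3-enoic acid, via lithium peroxycarboxylate 11 (not isolated)
Conditions: LiOH, 30% H2O2, THF/H2O 3:1, 0 °C; then aq Na2SO3; then 1 M HCl
Reagents that add atoms: hydrogen peroxide, OO; lithium hydroxide, [Li+].[OH-] (its lithium is found only in intermediate 11)
Why: Hydroperoxide attacks the exocyclic imide carbonyl selectively (standard removal of the Evans auxiliary) at 0 °C, mild enough to leave the α-centre and the β,γ-alkene alone, and sulfite reduces the peracid salt before acidification.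

Step 6
Reactants: 12 (R,E)-2-[4-(benzyloxy)-3-methoxybenzyl]-4-[4-(benzyloxy)-3-methoxyphenyl]but-3-enoic acid
Product: 13 chloromethyl (R,E)-2-[4-(benzyloxy)-3-methoxybenzyl]-4-[4-(benzyloxy)-3-methoxyphenyl]but-3-enoate
Conditions: ClCH2OSO2Cl, NaHCO3, n-Bu4NHSO4 (cat.), CH2Cl2/H2O, 0 °C to rt
Reagents that add atoms: chloromethyl chlorosulfate, ClCOS(=O)(=O)Cl
Why: Phase-transfer O-alkylation of the carboxylate by chloromethyl chlorosulfate (chlorosulfate leaves in preference to chloride) gives the chloromethyl ester with hydrogencarbonate as the only base, so the stereocentre is not touched.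

Step 7
Reactants: 13 chloromethyl (R,E)-2-[4-(benzyloxy)-3-methoxybenzyl]-4-[4-(benzyloxy)-3-methoxyphenyl]but-3-enoate
Product: 14 iodomethyl (R,E)-2-[4-(benzyloxy)-3-methoxybenzyl]-4-[4-(benzyloxy)-3-methoxyphenyl]but-3-enoate
Conditions: NaI (3 equiv), acetone, rt, dark; filtered, concentrated and used directly
Reagents that add atoms: sodium iodide, [Na+].[I-]
Why: Finkelstein halide exchange at the activated acyloxymethyl carbon, driven by precipitation of NaCl from acetone, gives the more easily reduced C–I bond.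

Step 8
Reactants: 14 iodomethyl (R,E)-2-[4-(benzyloxy)-3-methoxybenzyl]-4-[4-(benzyloxy)-3-methoxyphenyl]but-3-enoate
Product: 16 (3R,4R)-3-[4-(benzyloxy)-3-methoxybenzyl]-4-[4-(benzyloxy)-3-methoxybenzoyl]dihydrofuran-2(3H)-one, via alkoxysulfonium iodide 15 (not isolated)
Conditions: fac-Ir(ppy)3 (tris(2-phenylpyridinato)iridium, 1 mol %), NaHCO3 (2 equiv), degassed dry DMSO (0.01 M), blue LEDs (450 nm), 30–35 °C
Reagents that add atoms: dimethyl sulfoxide, CS(C)=O
Why: Proposed new method: photoexcited fac-Ir(ppy)3 should reduce the C–I bond of 14 to an acyloxymethyl radical at the future C5, which adds to the styrene carbon that becomes C4; the benzylic radical so formed is oxidised by the tetravalent iridium left behind (returning the trivalent catalyst), DMSO captures the cation as alkoxysulfonium salt 15, and hydrogencarbonate-assisted loss of dimethyl sulfide (Kornblum oxidation) gives the aryl ketone. The closest known reaction types are the photoredox keto-alkylation of styrenes by carbon radicals in DMSO and the atom-transfer radical lactonisation of allyl iodoacetates in polar media; an ester-tethered O–CH2 radical closing onto a styrene with Kornblum termination is not yet established. The lactone ring closes in the 5-exo-trig mode. C4 is controlled by the C3 centre already present: in the chair-like transition state of the 5-hexenyl-type closure the C3 benzyl group lies pseudo-equatorial and leads to the 3,4-trans ring, which is also the thermodynamic isomer reachable through the enol of the new ketone, while the benzylic centre of 15 is erased on oxidation. The step needs 5-exo rather than 6-endo closure, secured by the aryl group because only attack at the alkene carbon remote from it gives a benzylic radical, and it needs ring closure to outrun reduction or intermolecular addition of the radical, for which high dilution and the polar medium (which raises the population of the reactive E ester rotamer) are chosen. C3 should keep its configuration because nothing more basic than NaHCO3 is present, and E/Z photoisomerisation of the styrene is harmless since both isomers give the same benzylic radical.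

Step 9
Reactants: 16 (3R,4R)-3-[4-(benzyloxy)-3-methoxybenzyl]-4-[4-(benzyloxy)-3-methoxybenzoyl]dihydrofuran-2(3H)-one
Product: 17 (3R,4R)-3-(4-hydroxy-3-methoxybenzyl)-4-(4-hydroxy-3-methoxybenzoyl)dihydrofuran-2(3H)-one
Conditions: H2 (1 atm), 10% Pd/C, EtOAc, rt; stopped at full conversion
Reagents that add atoms: none
Why: Catalytic hydrogenolysis cleaves both aryl benzyl ethers under neutral conditions, should be faster than reduction of the aryl ketone, and leaves the lactone and the C3 and C4 centres untouched.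

Compound list
1 | 4-(benzyloxy)-3-methoxybenzaldehyde | COc1cc(C=O)ccc1OCc1ccccc1 | starting material
2 | (2-carboxyethyl)triphenylphosphonium bromide | OC(=O)CC[P+](c1ccccc1)(c1ccccc1)c1ccccc1.[Br-] | starting material
3 | (E)-4-[4-(benzyloxy)-3-methoxyphenyl]but-3-enoic acid | COc1cc(/C=C/CC(=O)O)ccc1OCc1ccccc1 | intermediate
4 | (R)-4-benzyloxazolidin-2-one | O=C1N[C@H](Cc2ccccc2)CO1 | starting material
5 | mixed anhydride of 3 with pivalic acid | COc1cc(/C=C/CC(=O)OC(=O)C(C)(C)C)ccc1OCc1ccccc1 | intermediate (not isolated)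
6 | (R)-4-benzyl-3-{(E)-4-[4-(benzyloxy)-3-methoxyphenyl]but-3-enoyl}oxazolidin-2-one | COc1cc(/C=C/CC(=O)N2[C@H](Cc3ccccc3)COC2=O)ccc1OCc1ccccc1 | intermediate
7 | [4-(benzyloxy)-3-methoxyphenyl]methanol | COc1cc(CO)ccc1OCc1ccccc1 | starting material
8 | 1-(benzyloxy)-4-(bromomethyl)-2-methoxybenzene | COc1cc(CBr)ccc1OCc1ccccc1 | intermediate
9 | sodium (Z)-dienolate of 6 (O-bound sodium; Z enolate, E styrene) | [Na+].[O-]/C(=C\C=C\c1ccc(OCc2ccccc2)c(OC)c1)N1[C@H](Cc2ccccc2)COC1=O | intermediate (not isolated)
10 | (R)-4-benzyl-3-{(R,E)-2-[4-(benzyloxy)-3-methoxybenzyl]-4-[4-(benzyloxy)-3-methoxyphenyl]but-3-enoyl}oxazolidin-2-one | COc1cc(C[C@H](/C=C/c2ccc(OCc3ccccc3)c(OC)c2)C(=O)N2[C@H](Cc3ccccc3)COC2=O)ccc1OCc1ccccc1 | intermediate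
11 | lithium (R,E)-2-[4-(benzyloxy)-3-methoxybenzyl]-4-[4-(benzyloxy)-3-methoxyphenyl]but-3-eneperoxoate | COc1cc(C[C@H](/C=C/c2ccc(OCc3ccccc3)c(OC)c2)C(=O)O[O-])ccc1OCc1ccccc1.[Li+] | intermediate (not isolated)
12 | (R,E)-2-[4-(benzyloxy)-3-methoxybenzyl]-4-[4-(benzyloxy)-3-methoxyphenyl]but-3-enoic acid | COc1cc(C[C@H](/C=C/c2ccc(OCc3ccccc3)c(OC)c2)C(=O)O)ccc1OCc1ccccc1 | intermediate
13 | chloromethyl (R,E)-2-[4-(benzyloxy)-3-methoxybenzyl]-4-[4-(benzyloxy)-3-methoxyphenyl]but-3-enoate | COc1cc(C[C@H](/C=C/c2ccc(OCc3ccccc3)c(OC)c2)C(=O)OCCl)ccc1OCc1ccccc1 | intermediate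
14 | iodomethyl (R,E)-2-[4-(benzyloxy)-3-methoxybenzyl]-4-[4-(benzyloxy)-3-methoxyphenyl]but-3-enoate | COc1cc(C[C@H](/C=C/c2ccc(OCc3ccccc3)c(OC)c2)C(=O)OCI)ccc1OCc1ccccc1 | intermediate
15 | alkoxysulfonium iodide: the 3,4-trans (3R,4R) lactone carrying at C4 a CH(OS+Me2)(4-benzyloxy-3-methoxyphenyl) group, both epimers at the benzylic carbon | COc1cc(C[C@H]2C(=O)OC[C@@H]2C(O[S+](C)C)c2ccc(OCc3ccccc3)c(OC)c2)ccc1OCc1ccccc1.[I-] | intermediate (not isolated)
16 | (3R,4R)-3-[4-(benzyloxy)-3-methoxybenzyl]-4-[4-(benzyloxy)-3-methoxybenzoyl]dihydrofuran-2(3H)-one | COc1cc(C[C@H]2C(=O)OC[C@@H]2C(=O)c2ccc(OCc3ccccc3)c(OC)c2)ccc1OCc1ccccc1 | intermediate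
17 | (3R,4R)-3-(4-hydroxy-3-methoxybenzyl)-4-(4-hydroxy-3-methoxybenzoyl)dihydrofuran-2(3H)-one (CNP0159909.1) | COc1cc(C[C@H]2C(=O)OC[C@@H]2C(=O)c2ccc(O)c(OC)c2)ccc1O | target

Total step count: 9. Longest linear sequence: 8 (steps 1, 2, 4, 5, 6, 7, 8, 9; step 3 is a one-step side branch).

Steps most likely to fail

1. Step 8 (the proposed new method). What may go wrong: the acyloxymethyl radical may be reduced or may add to a second molecule before the ester reaches the E rotamer needed for ring closure, or the benzylic cation may lose a proton instead of being captured by DMSO. The fallback uses known chemistry, sets out from aldehyde 1, uses bromide 8 and returns to the route at 16. Aldehyde 1 is condensed with propane-1,3-dithiol (BF3·OEt2, CH2Cl2) to 2-[4-(benzyloxy)-3-methoxyphenyl]-1,3-dithiane F1. F1 is deprotonated (n-BuLi, THF, −78 °C) and added in conjugate fashion to (5R)-5-[(1R,2S,5R)-menthyloxy]furan-2(5H)-one, anti to the menthyloxy group; the lactone enolate is then alkylated with bromide 8, anti to the new C4 substituent, to give (3R,4R,5R)-3-[4-(benzyloxy)-3-methoxybenzyl]-4-{2-[4-(benzyloxy)-3-methoxyphenyl]-1,3-dithian-2-yl}-5-[(1R,2S,5R)-menthyloxy]dihydrofuran-2(3H)-one F2. NaBH4/KOH in aqueous ethanol followed by acidification reduces the masked aldehyde carbon C5 and relactonises to (3R,4R)-3-[4-(benzyloxy)-3-methoxybenzyl]-4-{2-[4-(benzyloxy)-3-methoxyphenyl]-1,3-dithian-2-yl}dihydrofuran-2(3H)-one F3. MeI/CaCO3 in aqueous MeCN then unmasks the ketone and gives 16. This is the tandem conjugate addition–enolate alkylation established for trans-2,3-disubstituted butyrolactone lignans; it builds the C3–benzyl and C4–acyl bonds on a preformed ring and abandons the C4–C5 closure.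

2. Step 4. What may go wrong: alkylation of the extended, aryl-conjugated dienolate at its γ-carbon, or erosion of configuration at the doubly activated α-carbon by proton exchange with unreacted enolate. The fallback sets out from auxiliary 4 and returns at 10; it makes the stereocentre on a simpler dienolate and attaches the aryl group afterwards. Auxiliary 4 is acylated (n-BuLi, THF, −78 °C, (E)-but-2-enoyl chloride) to (R)-4-benzyl-3-[(E)-but-2-enoyl]oxazolidin-2-one F4. Deconjugative α-alkylation of F4 (NaN(SiMe3)2, THF, −78 °C, then bromide 8) gives (R)-4-benzyl-3-{(R)-2-[4-(benzyloxy)-3-methoxybenzyl]but-3-enoyl}oxazolidin-2-one F5. Aldehyde 1 is methylenated (Ph3P=CH2, THF) to 1-(benzyloxy)-2-methoxy-4-vinylbenzene F6. Cross-metathesis of F5 with F6 (second-generation Hoveyda–Grubbs catalyst, CH2Cl2, 40 °C) should give the E styrene 10.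

3. Step 5. What may go wrong: hydroxide-induced migration of the double bond toward conjugation with the carboxyl group, epimerisation at the α-carbon, or competing opening of the oxazolidinone ring. The fallback sets out from 10 and returns at 12; it removes the auxiliary by reduction and re-oxidises. LiBH4 (Et2O, 1 equiv H2O, 0 °C) gives (R,E)-2-[4-(benzyloxy)-3-methoxybenzyl]-4-[4-(benzyloxy)-3-methoxyphenyl]but-3-en-1-ol F7. Dess–Martin periodinane buffered with NaHCO3 (CH2Cl2, 0 °C) gives (R,E)-2-[4-(benzyloxy)-3-methoxybenzyl]-4-[4-(benzyloxy)-3-methoxyphenyl]but-3-enal F8. F8 is oxidised at once under Pinnick conditions (NaClO2, NaH2PO4, 2-methylbut-2-ene, t-BuOH/H2O) to acid 12.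

Further compounds
F1 | step 8 | 2-[4-(benzyloxy)-3-methoxyphenyl]-1,3-dithiane | COc1cc(C2SCCCS2)ccc1OCc1ccccc1
F2 | step 8 | (3R,4R,5R)-3-[4-(benzyloxy)-3-methoxybenzyl]-4-{2-[4-(benzyloxy)-3-methoxyphenyl]-1,3-dithian-2-yl}-5-[(1R,2S,5R)-menthyloxy]dihydrofuran-2(3H)-one | C[C@@H]1CC[C@H]([C@@H](C1)O[C@@H]2OC(=O)[C@H](Cc3ccc(OCc4ccccc4)c(OC)c3)[C@H]2C5(c3ccc(OCc4ccccc4)c(OC)c3)SCCCS5)C(C)C
F3 | step 8 | (3R,4R)-3-[4-(benzyloxy)-3-methoxybenzyl]-4-{2-[4-(benzyloxy)-3-methoxyphenyl]-1,3-dithian-2-yl}dihydrofuran-2(3H)-one | COc1cc(C[C@H]2C(=O)OC[C@@H]2C5(c3ccc(OCc4ccccc4)c(OC)c3)SCCCS5)ccc1OCc1ccccc1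
F4 | step 4 | (R)-4-benzyl-3-[(E)-but-2-enoyl]oxazolidin-2-one | C/C=C/C(=O)N1[C@H](Cc2ccccc2)COC1=O
F5 | step 4 | (R)-4-benzyl-3-{(R)-2-[4-(benzyloxy)-3-methoxybenzyl]but-3-enoyl}oxazolidin-2-one | COc1cc(C[C@H](C=C)C(=O)N2[C@H](Cc3ccccc3)COC2=O)ccc1OCc1ccccc1
F6 | step 4 | 1-(benzyloxy)-2-methoxy-4-vinylbenzene | COc1cc(C=C)ccc1OCc1ccccc1
F7 | step 5 | (R,E)-2-[4-(benzyloxy)-3-methoxybenzyl]-4-[4-(benzyloxy)-3-methoxyphenyl]but-3-en-1-ol | COc1cc(C[C@H](/C=C/c2ccc(OCc3ccccc3)c(OC)c2)CO)ccc1OCc1ccccc1
F8 | step 5 | (R,E)-2-[4-(benzyloxy)-3-methoxybenzyl]-4-[4-(benzyloxy)-3-methoxyphenyl]but-3-enal | COc1cc(C[C@H](/C=C/c2ccc(OCc3ccccc3)c(OC)c2)C=O)ccc1OCc1ccccc1
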